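**Assumption:** the target has no stereogenic element (no stereocentres; the prenyl alkene carries two identical methyls), so the "single enantiomer" is the one achiral constitution. The only stereocentre in the route (carbinol 13) is made racemic and removed by oxidation.

## Retrosynthetic overview

1. Pestalone G ⇐ global unmasking of a tris-MOM ether / dioxolane precursor (16); no rings are formed, both benzene rings are bought.
2. 16 ⇐ ketone-directed C–H prenylation of benzophenone 14 at its only ortho C–H (new step, forms the aryl–prenyl bond).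
3. 14 ⇐ aryllithium from ring-B bromide 12 + ring-A aldehyde 7, then oxidation.
4. Ring A (7): 2-chloro-3-methylphenol → OMe → steric Ir borylation/oxidation (OH para to Cl) → bromination → ortho-formylation → MOM.
5. Ring B (12): 1-bromo-3,5-dimethoxybenzene → Vilsmeier formylation → demethylation → MOM → dioxolane.

## Route

**Step 1**
Reactants: 1, 2-chloro-3-methylphenol
Product: 2, 2-chloro-1-methoxy-3-methylbenzene
Conditions: MeI, K2CO3, acetone, reflux
Reagents that add atoms: iodomethane, CI
Why: Williamson O-methylation of a phenoxide is routine and fixes the OMe next to Cl.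

**Step 2**
Reactants: 2
Product: 3, 2-(4-chloro-3-methoxy-5-methylphenyl)-4,4,5,5-tetramethyl-1,3,2-dioxaborolane
Conditions: B2pin2 (0.7 equiv), [Ir(OMe)(cod)]2 (1.5 mol%), dtbpy (3 mol%), THF, 80 °C
Reagents that add atoms: bis(pinacolato)diboron, CC1(C)OB(OC1(C)C)B1OC(C)(C)C(C)(C)O1
Why: Sterically controlled Ir-catalysed C–H borylation of a 1,2,3-trisubstituted arene goes to C5, the only C–H with no ortho substituent, and tolerates Ar–Cl.

**Step 3**
Reactants: 3
Product: 4, 4-chloro-3-methoxy-5-methylphenol
Conditions: 30% H2O2, aq NaOH, THF, 0 °C → rt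
Reagents that add atoms: hydrogen peroxide, OO
Why: Oxidation of the aryl boronate (1,2-aryl shift from B to O) gives the phenol with OH para to Cl, without relying on electrophilic regioselectivity.

**Step 4**
Reactants: 4
Product: 5, 2-bromo-4-chloro-5-methoxy-3-methylphenol
Conditions: NBS (1.0 equiv), MeCN, 0 °C, dark
Reagents that add atoms: N-bromosuccinimide, BrN1C(=O)CCC1=O
Why: Electrophilic aromatic bromination; with the para position blocked by Cl, Br enters ortho to OH and para to OMe rather than the site flanked by both oxygens.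

**Step 5**
Reactants: 5
Product: 6, 3-bromo-5-chloro-2-hydroxy-6-methoxy-4-methylbenzaldehyde
Conditions: MgCl2 (anhydrous), Et3N, (CH2O)n, THF, reflux
Reagents that add atoms: formaldehyde (from paraformaldehyde), C=O
Why: Casnati–Skattebøl Mg-phenoxide ortho-formylation is ortho-specific and works on o-bromophenols; only one ring C–H remains, so regiochemistry is unambiguous.

**Step 6**
Reactants: 6
Product: 7, 3-bromo-5-chloro-6-methoxy-2-(methoxymethoxy)-4-methylbenzaldehyde
Conditions: MOMCl, i-Pr2NEt, CH2Cl2, 0 °C → rt
Reagents that add atoms: chloromethyl methyl ether, COCCl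
Why: O-alkylation masks the acidic, chelating phenol for the organolithium and C–H activation steps and keeps the two ring-A oxygens differentiated (OMe stays, MOM leaves).

**Step 7**
Reactants: 8, 1-bromo-3,5-dimethoxybenzene
Product: 9, 2-bromo-4,6-dimethoxybenzaldehyde
Conditions: POCl3, DMF, 0 → 90 °C; then aq NaOAc
Reagents that add atoms: N,N-dimethylformamide, CN(C)C=O; water, O
Why: Vilsmeier–Haack formylation occurs para to one OMe and ortho to the other (ortho to Br), not at the position between the two OMe groups.

**Step 8**
Reactants: 9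
Product: 10, 2-bromo-4,6-dihydroxybenzaldehyde
Conditions: BBr3 (5 equiv), CH2Cl2, −78 °C → rt
Reagents that add atoms: none
Why: Lewis-acid ether cleavage removes both methyl ethers early, while nothing acid-sensitive is present, so ring B can be re-protected with mildly removable groups.

**Step 9**
Reactants: 10
Product: 11, 2-bromo-4,6-bis(methoxymethoxy)benzaldehyde
Conditions: MOMCl (3 equiv), i-Pr2NEt, CH2Cl2, 0 °C → rt
Reagents that add atoms: chloromethyl methyl ether, COCCl
Why: Standard bis-MOM protection gives ethers stable to BuLi, DMP and Rh(III) that are removed together with the ring-A MOM at the end.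

**Step 10**
Reactants: 11
Product: 12, 2-[2-bromo-4,6-bis(methoxymethoxy)phenyl]-1,3-dioxolane
Conditions: (TMSOCH2)2, TMSOTf (3 mol%), CH2Cl2, −78 → −20 °C; pyridine quench
Reagents that add atoms: 1,2-bis(trimethylsilyloxy)ethane, C[Si](C)(C)OCCO[Si](C)(C)C
Why: Noyori acetalisation is aprotic and run cold with catalytic TMSOTf, so it protects the aldehyde without cleaving the aryl MOM ethers.

**Step 11**
Reactants: 12 (1.15 equiv) and 7 (1.0 equiv)
Product: 13, (3-bromo-5-chloro-6-methoxy-2-(methoxymethoxy)-4-methylphenyl)[2-(1,3-dioxolan-2-yl)-3,5-bis(methoxymethoxy)phenyl]methanol (racemic)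
Conditions: 12, n-BuLi (1.10 equiv), THF, −78 °C, 20 min; then 7, −78 → −40 °C; aq NH4Cl
Reagents that add atoms: none
Why: Br–Li exchange on 12 is complete before 7 is added, and 1,2-addition of the aryllithium to the aldehyde is far faster than ArLi/ArBr exchange at −78 °C; the new carbinol centre is formed racemic and is removed in step 12.

**Step 12**
Reactants: 13
Product: 14, (3-bromo-5-chloro-6-methoxy-2-(methoxymethoxy)-4-methylphenyl)[2-(1,3-dioxolan-2-yl)-3,5-bis(methoxymethoxy)phenyl]methanone
Conditions: Dess–Martin periodinane, NaHCO3, CH2Cl2, rt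
Reagents that add atoms: none
Why: Buffered Dess–Martin oxidation converts hindered benzhydrols to benzophenones without touching the acetal, MOM ethers or aryl halides.

**Step 13**
Reactants: 14 and 15, 3-methylbuta-1,2-diene (3 equiv)
Product: 16, (3-bromo-5-chloro-6-methoxy-2-(methoxymethoxy)-4-methylphenyl)[2-(1,3-dioxolan-2-yl)-3,5-bis(methoxymethoxy)-6-(3-methylbut-2-en-1-yl)phenyl]methanone
Conditions: [Cp*Rh(MeCN)3](SbF6)2 (5 mol%), NaOPiv (20 mol%), PivOH (0.5 equiv), DCE, 4 Å MS, 60 °C, sealed tube
Reagents that add atoms: 3-methylbuta-1,2-diene, CC(C)=C=C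
Why: Proposed new method: diaryl-ketone-directed, redox-neutral ortho C–H prenylation — the ketone oxygen binds cationic Cp*Rh(III), pivalate-assisted concerted metalation–deprotonation occurs at C6′–H (the only C–H ortho to the carbonyl on either ring, so C4′ between the two OMOM groups cannot react), the aryl–Rh bond adds across the unsubstituted C=C of the allene with aryl going to the terminal CH2, and PivOH protonates the resulting alkenyl–Rh to release Ar–CH2–CH=CMe2 and regenerate Rh(III); the closest known chemistry is amide- or heteroaryl-directed Rh(III)/Co(III)/Mn(I) C–H prenylation with 1,1-dimethylallene and ketone-directed Rh(III) C–H olefination, neither shown with a weak ketone director at an alkoxy-flanked site of a tri-ortho-substituted benzophenone.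

**Step 14**
Reactants: 16
Product: 17, Pestalone G, 2-(3-bromo-5-chloro-2-hydroxy-6-methoxy-4-methylbenzoyl)-4,6-dihydroxy-3-(3-methylbut-2-en-1-yl)benzaldehyde
Conditions: TMSOTf (12 equiv), 2,2′-bipyridyl (18 equiv), CH2Cl2, 0 °C → rt; then H2O/THF, rt
Reagents that add atoms: water, O
Why: Silyl triflate/bipyridyl converts aryl MOM ethers (via pyridinium salts) to silyl ethers and opens the dioxolane, and water then releases the three phenols and the aldehyde under near-neutral conditions, avoiding the strong acid that cyclises o-prenylphenols to chromans and the bases or amines that rearrange o-formylbenzophenones.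

## Compound list

1 | 2-chloro-3-methylphenol | Cc1cccc(O)c1Cl | starting material
2 | 2-chloro-1-methoxy-3-methylbenzene | COc1cccc(C)c1Cl | intermediate
3 | 2-(4-chloro-3-methoxy-5-methylphenyl)-4,4,5,5-tetramethyl-1,3,2-dioxaborolane | COc1cc(cc(C)c1Cl)B1OC(C)(C)C(C)(C)O1 | intermediate
4 | 4-chloro-3-methoxy-5-methylphenol | COc1cc(O)cc(C)c1Cl | intermediate
5 | 2-bromo-4-chloro-5-methoxy-3-methylphenol | COc1cc(O)c(Br)c(C)c1Cl | intermediate
6 | 3-bromo-5-chloro-2-hydroxy-6-methoxy-4-methylbenzaldehyde | COc1c(Cl)c(C)c(Br)c(O)c1C=O | intermediate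
7 | 3-bromo-5-chloro-6-methoxy-2-(methoxymethoxy)-4-methylbenzaldehyde | COCOc1c(Br)c(C)c(Cl)c(OC)c1C=O | intermediate
8 | 1-bromo-3,5-dimethoxybenzene | COc1cc(Br)cc(OC)c1 | starting material
9 | 2-bromo-4,6-dimethoxybenzaldehyde | COc1cc(Br)c(C=O)c(OC)c1 | intermediate
10 | 2-bromo-4,6-dihydroxybenzaldehyde | Oc1cc(Br)c(C=O)c(O)c1 | intermediate
11 | 2-bromo-4,6-bis(methoxymethoxy)benzaldehyde | COCOc1cc(Br)c(C=O)c(OCOC)c1 | intermediate
12 | 2-[2-bromo-4,6-bis(methoxymethoxy)phenyl]-1,3-dioxolane | COCOc1cc(Br)c(C2OCCO2)c(OCOC)c1 | intermediate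
13 | (3-bromo-5-chloro-6-methoxy-2-(methoxymethoxy)-4-methylphenyl)[2-(1,3-dioxolan-2-yl)-3,5-bis(methoxymethoxy)phenyl]methanol, racemic | COCOc1cc(C(O)c2c(OC)c(Cl)c(C)c(Br)c2OCOC)c(C2OCCO2)c(OCOC)c1 | intermediate
14 | (3-bromo-5-chloro-6-methoxy-2-(methoxymethoxy)-4-methylphenyl)[2-(1,3-dioxolan-2-yl)-3,5-bis(methoxymethoxy)phenyl]methanone | COCOc1cc(C(=O)c2c(OC)c(Cl)c(C)c(Br)c2OCOC)c(C2OCCO2)c(OCOC)c1 | intermediate
15 | 3-methylbuta-1,2-diene | CC(C)=C=C | starting material
16 | (3-bromo-5-chloro-6-methoxy-2-(methoxymethoxy)-4-methylphenyl)[2-(1,3-dioxolan-2-yl)-3,5-bis(methoxymethoxy)-6-(3-methylbut-2-en-1-yl)phenyl]methanone | COCOc1cc(OCOC)c(C2OCCO2)c(C(=O)c2c(OC)c(Cl)c(C)c(Br)c2OCOC)c1CC=C(C)C | intermediate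
17 | Pestalone G | COc1c(Cl)c(C)c(Br)c(O)c1C(=O)c1c(C=O)c(O)cc(O)c1CC=C(C)C | target

## Summary

Total steps: 14. Longest linear sequence: 10 (steps 1–6, then 11–14); the ring-B branch is 4 steps (7–10).

Three steps most likely to fail:

1. **Step 13 (proposed new C–H prenylation).** Risks are weak ketone coordination at a crowded site, addition of the alkenyl–Rh to the ketone, or wrong allene regiochemistry. Fallback (known chemistry): iodinate 14 electrophilically at C6′ (NIS or IPy2BF4; para to the 3′-OMOM, as 3,5-dialkoxyarenes halogenate at 2/6 and not 4), then run a Stille coupling with tributyl(3-methylbut-2-enyl)stannane (Pd(PPh3)4, LiCl, DMF), which is selective for the aryl iodide over the di-ortho-substituted ring-A bromide.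

2. **Step 14 (global deprotection).** Risks are chroman formation from the o-prenylphenol and lactone formation from the o-formylbenzophenone. Fallback: redesign the protecting groups so ring-B phenols are TBS ethers (installed in step 9). Then remove the dioxolane and the chelation-labile ring-A MOM with mild acid (PPTS, wet acetone/MeOH) while the oxygen next to the prenyl group is still silylated, and finish with buffered fluoride (HF·pyridine or TBAF/AcOH).

3. **Step 11 (fragment coupling).** Risks are ArLi/ArBr scrambling on 7 or slow addition to the di-ortho-substituted aldehyde. Fallback: reverse the polarity. Protect phenol 5 as its MOM ether and magnesiate its single ring C–H (between OMOM and OMe) with TMPMgCl·LiCl, which tolerates Ar–Br and Ar–Cl. Add this to the ring-B aldehyde made from 12 by Br–Li exchange/DMF, then oxidise as in step 12; this also removes step 5.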